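The summer and dusk runs were charged with different amounts of free monomer, yet each lost about the same amount to something other than chains, and on a repeat that gap is the first thing to watch.

| flask | free monomer | protic impurity | initiator | remark | time |
|---|---|---|---|---|---|
| summer | 0.13 M | 0.030 M | 0.50 mM | run made earlier |  |
| dusk | 0.30 M | 0.030 M | 0.50 mM | run made earlier |  |
| delta | 0.10 M | 0.0300 M | 0.50 mM |  | 15 h |
| eta | 0.20 M | 0.0300 M | 0.50 mM |  | 15 h |

| run | time / h | monomer in chains / % | free monomer / % |
|---|---|---|---|
| summer | 1.33 | 7 | 78 |
| summer | 2.00 | 15 | 72 |
| summer | 3.00 | 26 | 62 |
| summer | 5.00 | 38 | 43 |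
| summer | 10.0 | 57 | 22 |
| summer | 15.0 | 64 | 10 |
| dusk | 2.50 | 28 | 64 |
| dusk | 5.00 | 43 | 47 |
| dusk | 8.00 | 58 | 28 |
| dusk | 10.0 | 65 | 23 |
| dusk | 12.0 | 71 | 18 |
| dusk | 15.0 | 77 | 13 |

(readings scatter by 1.5 percentage points)

- the average divides the monomer in chains by the number of chains begun, living and dead together
- the earlier runs do not show the number of chains; that part of a forecast is a guess

* which of the two ends with the longer chains by the average number of monomer units in a chain (chains begun, living or dead) ("neither" if they lie within 10%) (delta / eta / neither)
* average number of monomer units in a chain (chains begun, living or dead) at the end, delta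
* average number of monomer units in a chain (chains begun, living or dead) at the end, eta

The earliest rung is that gap. The dusk run is short by 0.0240 M at 2.50 h and 0.0300 M at 15.0 h, and the summer run by 0.0338 M at 15.0 h, against 0.030 M of protic impurity in each. So each impurity molecule appears to take one free monomer out of reach.

The next rung is the pseudo-first-order fall of free monomer. Between 2.50 h and 8.00 h the dusk readings give 0.150 h⁻¹, a half-life of 4.61 h, which is longer than the 2.50 h of the first rung.

The last rung is the end of the run, 3.25 such half-lives after the start. By then the monomer left after the impurity's toll stands mostly in chains: 83.2% in summer and 85.6% in dusk, so 84.4% is carried over.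

Time drops out of one ratio, the ceiling length, which is the free monomer left after the impurity's toll, divided by the initiator, taking one chain per initiator as a guess:

ceiling, delta = 140; ceiling, eta = 340

length at the end = share × ceiling: delta 118, eta 287

The forecast differs from this reckoning by a few units: eta longer, with 115 (60 to 150) for delta and 290 (150 to 370) for eta, and the caution “Chain count is a guess”.

The flasks give eta as the longer, with 290 for eta and 120 for delta.

    monomer in chains + living end → free monomer + living end, rate k1*[living end] as long as [monomer in chains] is above zero (k = 0.0319 min⁻¹)
    free monomer + living end → monomer in chains + living end, rate k2*[living end]*[free monomer] (k = 4.82 M⁻¹ min⁻¹)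
    free monomer + initiator → living end + monomer in chains (k = 0.215 M⁻¹ min⁻¹)
    protic impurity + free monomer → quenched substrate (k = 0.0614 M⁻¹ min⁻¹)

In delta, monomer in chains is made 6.89 times faster than it is used up at 4.75 h, and still 2.02 times faster at 15.0 h, when free monomer stands at 13.3% of its charge. Left for 150 h, delta reaches 127, which is 90.8% of its ceiling. For a neighbour of delta charged with 0.17 M of free monomer, ceiling times share gives 236, and that flask ends at 238.

All runs were generated by integration from invented constants; the scatter is artificial.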